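**Numbering.** Atoms: C1 is the quaternary carbinol carbon, C7 its CH2O arm, C2 the CH(OBz) carbon, C3=C4 the alkene, C5 and C6 the CH(OH) carbons. "Hydroxyl face" is the ring face that carries the C1 hydroxyl, "arm face" the face that carries C7. Compounds: 1 benzoic acid, 2 dihydro acid, 3 methyl ester, 4 its sodium dienolate, 5 hydroxy ester, 6 diol, 7 benzoyl chloride, 8 dienol benzoate, 9 cumene hydroperoxide, 10 epoxy alcohol, 11 triol, 12 acetonide, 13 silyl ether, 14 hydroperoxide, 15 allylic alcohol, 16 protected dibenzoate, 17 target.

## Analysis of the target

Compound 17 is a single carbocycle, a cyclohex-3-ene (C1–C6, alkene C3=C4), in which every sp3 ring carbon carries oxygen and the quaternary C1 also bears the C7H2OBz arm. It has four stereocentres, (1S,2S,5R,6S). The C1 and C6 hydroxyls lie on the hydroxyl face, while the C2 benzoate and the C5 hydroxyl lie on the arm face. Thus C1–O/C6–O are cis, C5–O/C6–O trans, C1–O/C2–O trans, and C2–O/C5–O cis across the alkene. The sensitive points are two benzoates next to free hydroxyls (1,2- and 1,3-acyl shifts under base or fluoride), an allylic ester at C2 and an allylic alcohol at C5, and a tertiary carbinol. The difficulty is twofold: five oxygens must be told apart so that only C2 and C7 are acylated, and the quaternary C1 must be fixed relative to three neighbours in a ring that has no carbon substituent to bias a face. The strategy rests on one feature: without the C2, C5 and C6 oxygens the ring is a 1-substituted cyclohexa-2,5-dien-1-ol. In it C1 sits on a mirror plane between two enantiotopic alkenes, C2=C3 and C5=C6, and its tertiary hydroxyl can anchor a catalyst. All six ring carbons and C7 then map onto a benzoic acid skeleton.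

## Retrosynthetic reasoning

**17 to 16.** The O–C bonds of a C1/C6 acetonide and the O–Si bond of a C5 silyl ether are added in the backward sense. The C2 hydroxyl can be acylated alone only if C5–OH and C6–OH are masked, and the cis C1/C6 pair takes a cyclic acetal that also caps C1–OH. Both groups fall to acid, under which the benzoates do not migrate, so the forward step is one acidic hydrolysis.

**16 to 15 and 7.** The C2 O–acyl bond is cut. The C7 benzoate is older: it is carried from the start and serves as the protecting group of the primary alcohol throughout. The C2 ester is put on late because the C2 oxygen itself arrives late.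

**15 to 13 (through 14).** The C2–O bond is cut and the alkene is moved back from C3=C4 to C2=C3, with a hydrogen returned to C4. This is the retron of an ene-type photooxygenation. It is chosen because C1 has no hydrogen, so only one regiochemical outcome exists. The cut removes the C2 stereocentre and leads back to the alkene that the key step leaves untouched. The forward step has to deliver oxygen to the arm face.

**13 to 12 to 11.** The O–Si bond at C5 and the acetal at C1/C6 are removed in turn. The forward acetalisation must select the cis C1/C6 diol over the trans C5/C6 diol, which ring strain should ensure.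

**11 to 10.** The C5–O bond to the newer hydroxyl is cut, which gives back an oxirane across C5/C6 on the hydroxyl face. A trans C5/C6 diol whose C6 oxygen is cis to C1–OH is exactly what anti opening at C5 of a syn epoxy alcohol gives. The forward hydrolysis has to attack C5 and not the neopentyl-like C6.

**10 to 8 and 9.** Both C–O bonds of the oxirane are cut. This is the central disconnection: C1, C5 and C6 collapse into a choice between two enantiotopic alkenes of the achiral dienol 8, and the oxygen comes from hydroperoxide 9. The forward reaction must choose one alkene (absolute configuration) and the hydroxyl face (relative configuration). A chiral bishydroxamate complex of tetravalent hafnium bound to the C1 alkoxide is asked to do both.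

**8 to 6 and 7.** The C7 O–acyl bond is cut. Acylating the primary hydroxyl of 6 with 7 installs the ester that 17 needs and leaves the tertiary hydroxyl as the only donor for the catalyst.

**6 to 5 to 3 (through 4) to 2 to 1.** C7 is returned to the ester oxidation level (hydride reduction forward). The C1–O bond is then cut (oxidation of dienolate 4 forward), the ester is traced to acid 2, and the two sp3 ring carbons of 2 are traced to the arene 1 (Birch reduction forward). The oxygen is put on C1 in a separate aprotic enolate step and not in the reducing medium of the dearomatisation, because an electrophilic oxidant can then be dosed against a defined enolate.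

## Alternatives that were turned down

**Alternative 1:** The ring bond C1–C2 and the C7–O bond are disconnected together. The forward key step is an intramolecular nitrile oxide cycloaddition: an oxime at C2 of a Z-enal chain is oxidised with hypochlorite and the dipole adds across a C1=C7 silyl enol ether. This gives the fused isoxazoline A1, with the cyclohexene, the quaternary C1 and its oxygen in place. C5 and C6 are bought as a trans-diol acetonide; with both carbinol centres retained this requires (2S,3S)-tartaric acid A2, the less common antipode.
- For: the absolute configuration of C5 and C6 is not induced but purchased, and on this point the alternative is stronger than the chosen route. The C3=C4 alkene is present from the start.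
- Against: in A1 the carbon C2 is the C=N carbon. After N–O cleavage it is a ketone conjugated to C3=C4, so the C2 stereocentre still has to be set by a 1,2-reduction next to a quaternary centre, and the N–O cleavage must spare the alkene.
- Against: the Z-enal can isomerise to the E isomer, which cannot reach the dipolarophile. The acetonide spans a trans diol, so the cyclisation builds a trans-fused dioxolane onto the forming ring, and C1 depends on induction from C6 alone.
- Comparison: both termini of A2 need chain extension, so the route is no shorter. The chosen strategy offers in place of the secure chiral pool a C2 oxygen that arrives with its alkene and its configuration in one step, with no redox adjustment at C2.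

**Alternative 2:** The C5–C6 bond (aldol) and the C1–C2 bond (nitroaldol) are disconnected. In the forward key step rabbit muscle aldolase joins dihydroxyacetone phosphate A3 to 4-nitrobutanal A4, and the nitronate carbon then closes onto the C1 ketone (Henry reaction) to give the nitrocyclitol phosphate A5.
- For: two C–C bonds and the C1, C5 and C6 centres form in water without protecting groups. The enzyme's control of the C5/C6 threo diol is dependable, which is stronger than an untested catalyst.
- Against: A5 has methylenes at C3 and C4 and nitrogen at C2. The target needs a Nef-type conversion to a C2 carbonyl, introduction of the C3=C4 unsaturation and a stereoselective reduction at C2, all on a polar polyol.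
- Against: the nitroaldol is reversible, so C1 and C2 are under thermodynamic control. After dephosphorylation five hydroxyls remain, and C2 cannot be benzoylated beside C5 and C6 without extra protection steps.
- Comparison: the chosen strategy gives up the certainty of enzymatic stereocontrol. In return the oxygens arrive one after another, already differentiated, and the alkene is never lost.

**Alternative 3:** The C1–C2 bond is disconnected by a [3,3] shift. A six-membered lactone derived from D-mannose A7, carrying an (E)-2-alkoxyvinyl group on the ring-oxygen carbon, is converted with a potassium amide base and a silyl chloride into its silyl ketene acetal. Ireland–Claisen rearrangement contracts the ring to the cyclohexenecarboxylic acid A6 with C3=C4 formed at once.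
- For: C5 and C6 come from the sugar, and C1 and C2 are set through a lactone-constrained boat-like transition state. A6 already carries a differentiated C2 oxygen and the same C1/C6 acetonide and C5 silyl ether that the chosen end game uses. In stereochemical security, and in having the C2 oxygen early, this alternative is stronger.
- Against: the lactone takes many steps from A7 (selective protection, oxidation, E-selective enol ether formation). The lactone enolate has a β-oxygen that can be eliminated, and a quaternary centre must form in a boat transition state.
- Against: after the key step the carboxyl must be reduced and benzoylated, the C2 ether cleaved and C2 benzoylated, so the sequence is clearly longer.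
- Comparison: the chosen route reaches the same protected pattern in twelve steps from an arene. It pays for this with one unproven asymmetric step.

Key step: step 6

Assumption: the sense in which the hafnium bishydroxamate catalyst selects between the two alkenes cannot be assigned in advance for this substrate type; the ligand from (1R,2R)-cyclohexane-1,2-diamine is written, and its antipode is to be used if the first run gives the enantiomer of 10.

## Route

Step 1
Reactants: 1 benzoic acid
Product: 2 cyclohexa-2,5-diene-1-carboxylic acid
Conditions: Na, NH3(l), EtOH, −78 °C to −33 °C; NH4Cl; then aq. HCl to pH 2, 0 °C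
Reagents that add atoms: none
Why: Birch reduction: electron transfer to the benzoate and protonation at C4 and C1 leave the two alkenes unconjugated, the regiochemistry typical of an arene with a carboxylate substituent; quenching with NH4Cl before the ammonia is removed keeps the 2,5-diene from moving into conjugation. No stereocentre is formed.

Step 2
Reactants: 2 cyclohexa-2,5-diene-1-carboxylic acid
Product: 3 methyl cyclohexa-2,5-diene-1-carboxylate
Conditions: MeI, KHCO3, DMF, rt
Reagents that add atoms: iodomethane, CI
Why: Carboxylate O-alkylation (SN2 on iodomethane): bicarbonate is too weak a base to remove the doubly allylic C1–H, so neither C-alkylation nor isomerisation of the diene is expected, and no acid is present that could aromatise the ring.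

Step 3
Reactants: 3 methyl cyclohexa-2,5-diene-1-carboxylate
Product: 5 methyl 1-hydroxycyclohexa-2,5-diene-1-carboxylate, via sodium dienolate 4 (not isolated)
Conditions: NaN(SiMe3)2, THF, −78 °C; then 2-(benzenesulfonyl)-3-phenyloxaziridine, −78 °C; aq. NH4Cl
Reagents that add atoms: 2-(benzenesulfonyl)-3-phenyloxaziridine, O=S(=O)(c1ccccc1)N1OC1c1ccccc1
Why: Davis-type enolate oxidation: the doubly allylic, ester-activated C1–H is removed at low temperature and the cross-conjugated dienolate 4 takes the electrophilic oxygen at its α-carbon, the usual site of kinetic attack on Birch ester enolates, so both alkenes stay isolated. The sodium counter-ion limits addition of 4 to the sulfonimine by-product; C1 lies on a mirror plane, so no stereocentre arises.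

Step 4
Reactants: 5 methyl 1-hydroxycyclohexa-2,5-diene-1-carboxylate
Product: 6 1-(hydroxymethyl)cyclohexa-2,5-dien-1-ol
Conditions: LiAlH4, THF, 0 °C; Na2SO4·10H2O
Reagents that add atoms: none
Why: Ester reduction with LiAlH4 to the primary alcohol; the isolated alkenes and the tertiary alkoxide are inert, and the neutral sulfate work-up avoids acid, which would dehydrate the bis-allylic carbinol to an arene.

Step 5
Reactants: 6 1-(hydroxymethyl)cyclohexa-2,5-dien-1-ol; 7 benzoyl chloride
Product: 8 (1-hydroxycyclohexa-2,5-dien-1-yl)methyl benzoate
Conditions: BzCl (1.05 equiv), pyridine, CH2Cl2, −20 °C to 0 °C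
Reagents that add atoms: benzoyl chloride 7, O=C(Cl)c1ccccc1
Why: Selective O-acylation: the primary hydroxyl reacts with one equivalent of acid chloride at low temperature while the tertiary, doubly allylic hydroxyl does not. The benzoate is the ester required at C7 in 17 and leaves C1–OH as the only binding site for the catalyst of step 6.

Step 6
Reactants: 8 (1-hydroxycyclohexa-2,5-dien-1-yl)methyl benzoate; 9 cumene hydroperoxide
Product: 10 [(1S,2S,6S)-2-hydroxy-7-oxabicyclo[4.1.0]hept-3-en-2-yl]methyl benzoate (syn epoxy alcohol: oxirane across C5/C6 on the hydroxyl face)
Conditions: Hf(OtBu)4 (10 mol%), N,N'-[(1R,2R)-cyclohexane-1,2-diyl]bis(N-hydroxy-2,2-diphenylacetamide) (12 mol%), cumene hydroperoxide (1.5 equiv), 4 Å molecular sieves, toluene, 0 °C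
Reagents that add atoms: cumene hydroperoxide 9, CC(C)(OO)c1ccccc1
Why: Proposed new method: the closest known reaction type is the hydroxyl-directed catalytic asymmetric epoxidation of tertiary allylic alcohols on bishydroxamate complexes of tetravalent hafnium, together with the desymmetrisation of divinyl and cyclohexa-2,5-dienyl carbinols by directed epoxidation; an endocyclic tertiary bis-allylic carbinol has not been desymmetrised in this way. The C1 alkoxide of 8 and the peroxide from 9 are expected to bind to the same hafnium centre, and the activated peroxide oxygen is passed to one ring alkene in a concerted transition state in which both C–O bonds form together, so the oxirane closes by a [2+1] oxygen transfer and not by displacement. Because the oxygen is delivered from the metal that holds the C1 oxygen, it can reach only the hydroxyl face, which fixes C5 and C6 relative to C1 (substrate control through the C1–O–Hf tether). Which of the two enantiotopic alkenes reacts is decided by the twofold-symmetric ligand, whose aryl groups should leave room for only one allylic arm near the bound peroxide; this single choice sets the absolute configuration of C1, C5 and C6 together (catalyst control). The step needs group selectivity between two enantiotopic cis-alkenes, face selectivity, and chemoselectivity against ionisation of the bis-allylic carbinol and against oxidation of the C4 methylene; the flat ring holds both alkenes at a fixed distance from the bound alkoxide, the d0 metal has no one-electron chemistry, and the CH2OBz arm on C1 lowers the tendency to ionise. Any wrongly selected enantiomer still carries the alkene that the catalyst prefers and should go on faster to the meso bis-epoxide, so the optical purity of 10 should rise with conversion at a small cost in material.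

Step 7
Reactants: 10 [(1S,2S,6S)-2-hydroxy-7-oxabicyclo[4.1.0]hept-3-en-2-yl]methyl benzoate
Product: 11 [(1S,5R,6S)-1,5,6-trihydroxycyclohex-2-en-1-yl]methyl benzoate
Conditions: HClO4 (cat.), THF–H2O (2:1), 0 °C to rt
Reagents that add atoms: water, O
Why: Acid-catalysed epoxide hydrolysis with inversion (borderline SN2): water attacks C5, the oxirane carbon remote from the quaternary, oxygen-bearing C1, whose bulk and inductive pull disfavour bond formation at C6. Inversion at C5 places the new hydroxyl on the arm face, trans to the retained C6 oxygen, which stays cis to C1–OH.

Step 8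
Reactants: 11 [(1S,5R,6S)-1,5,6-trihydroxycyclohex-2-en-1-yl]methyl benzoate
Product: 12 [(3aS,4R,7aS)-4-hydroxy-2,2-dimethyl-3a,4,5,7a-tetrahydro-1,3-benzodioxol-7a-yl]methyl benzoate (C1/C6 acetonide, C5–OH free)
Conditions: Me2C(OMe)2, pyridinium p-toluenesulfonate (cat.), acetone, rt
Reagents that add atoms: 2,2-dimethoxypropane, COC(C)(C)OC
Why: Acetal exchange under thermodynamic control: only the cis C1/C6 diol can close an unstrained cis-fused dioxolane, whereas the trans C5/C6 pair would need a trans-fused five-membered ring on a cyclohexene. This caps C1–OH and C6–OH in one step and leaves C5–OH free.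

Step 9
Reactants: 12 [(3aS,4R,7aS)-4-hydroxy-2,2-dimethyl-3a,4,5,7a-tetrahydro-1,3-benzodioxol-7a-yl]methyl benzoate
Product: 13 [(3aS,4R,7aS)-4-{[tert-butyl(dimethyl)silyl]oxy}-2,2-dimethyl-3a,4,5,7a-tetrahydro-1,3-benzodioxol-7a-yl]methyl benzoate
Conditions: TBSOTf, 2,6-lutidine, CH2Cl2, −78 °C to 0 °C
Reagents that add atoms: tert-butyldimethylsilyl trifluoromethanesulfonate, CC(C)(C)[Si](C)(C)OS(=O)(=O)C(F)(F)F
Why: Silylation of the one remaining hydroxyl with a silyl triflate and a hindered base; the ether keeps the C5 oxygen from being acylated in step 11.

Step 10
Reactants: 13 [(3aS,4R,7aS)-4-{[tert-butyl(dimethyl)silyl]oxy}-2,2-dimethyl-3a,4,5,7a-tetrahydro-1,3-benzodioxol-7a-yl]methyl benzoate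
Product: 15 [(3aS,4R,7S,7aR)-4-{[tert-butyl(dimethyl)silyl]oxy}-7-hydroxy-2,2-dimethyl-3a,4,7,7a-tetrahydro-1,3-benzodioxol-7a-yl]methyl benzoate (C2 allylic alcohol on the arm face), via allylic hydroperoxide 14 (not isolated)
Conditions: O2, hν (white LED), tetraphenylporphyrin (cat.), CDCl3, 0 °C; then PPh3, 0 °C to rt
Reagents that add atoms: dioxygen, O=O
Why: Schenck ene reaction of singlet oxygen followed by phosphine reduction of the O–O bond. C1 has no hydrogen, so oxygen can bond only at C2 while a hydrogen leaves C4 and the alkene moves to C3=C4; in the favoured half-chair (C5 and C6 oxygens equatorial) the C1–O bond is pseudoaxial on the hydroxyl face and the C4–H on the arm face is pseudoaxial, so the suprafacial ene process should run on the arm face, away from the dioxolane and its repelling oxygen, and set C2–O trans to C1–O.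

Step 11
Reactants: 15 [(3aS,4R,7S,7aR)-4-{[tert-butyl(dimethyl)silyl]oxy}-7-hydroxy-2,2-dimethyl-3a,4,7,7a-tetrahydro-1,3-benzodioxol-7a-yl]methyl benzoate; 7 benzoyl chloride
Product: 16 [(3aS,4R,7S,7aR)-7-(benzoyloxy)-4-{[tert-butyl(dimethyl)silyl]oxy}-2,2-dimethyl-3a,4,7,7a-tetrahydro-1,3-benzodioxol-7a-yl]methyl benzoate
Conditions: BzCl, pyridine, 4-(dimethylamino)pyridine (cat.), CH2Cl2, 0 °C to rt
Reagents that add atoms: benzoyl chloride 7, O=C(Cl)c1ccccc1
Why: Acylation of a hindered secondary allylic alcohol with acid chloride and 4-(dimethylamino)pyridine as acyl-transfer catalyst; it is the only free hydroxyl, so no selectivity is needed and C2 keeps its configuration.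

Step 12
Reactants: 16 [(3aS,4R,7S,7aR)-7-(benzoyloxy)-4-{[tert-butyl(dimethyl)silyl]oxy}-2,2-dimethyl-3a,4,7,7a-tetrahydro-1,3-benzodioxol-7a-yl]methyl benzoate
Product: 17 [(1S,2S,5R,6S)-2-(benzoyloxy)-1,5,6-trihydroxycyclohex-3-en-1-yl]methyl benzoate
Conditions: TFA–H2O (9:1), 0 °C to rt; evaporation with toluene
Reagents that add atoms: none
Why: Acid hydrolysis of the acetonide and of the silyl ether in one operation; acid is chosen over fluoride or base because benzoates next to free hydroxyls migrate under basic conditions, and the allylic C2 and C5 oxygens are flanked by electron-poor carbons that resist ionisation. No stereocentre is touched.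

## Compound list

1 | benzoic acid | OC(=O)c1ccccc1 | starting material
2 | cyclohexa-2,5-diene-1-carboxylic acid | OC(=O)C1C=CCC=C1 | intermediate
3 | methyl cyclohexa-2,5-diene-1-carboxylate | COC(=O)C1C=CCC=C1 | intermediate
4 | sodium (cyclohexa-2,5-dien-1-ylidene)(methoxy)methanolate (dienolate of 3; not isolated) | COC([O-])=C1C=CCC=C1.[Na+] | intermediate
5 | methyl 1-hydroxycyclohexa-2,5-diene-1-carboxylate | COC(=O)C1(O)C=CCC=C1 | intermediate
6 | 1-(hydroxymethyl)cyclohexa-2,5-dien-1-ol | OCC1(O)C=CCC=C1 | intermediate
7 | benzoyl chloride | O=C(Cl)c1ccccc1 | starting material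
8 | (1-hydroxycyclohexa-2,5-dien-1-yl)methyl benzoate | O=C(OCC1(O)C=CCC=C1)c1ccccc1 | intermediate
9 | cumene hydroperoxide | CC(C)(OO)c1ccccc1 | starting material
10 | [(1S,2S,6S)-2-hydroxy-7-oxabicyclo[4.1.0]hept-3-en-2-yl]methyl benzoate | O=C(OC[C@@]1(O)C=CC[C@H]2[C@@H]1O2)c1ccccc1 | intermediate
11 | [(1S,5R,6S)-1,5,6-trihydroxycyclohex-2-en-1-yl]methyl benzoate | O=C(OC[C@@]1(O)C=CC[C@@H](O)[C@@H]1O)c1ccccc1 | intermediate
12 | [(3aS,4R,7aS)-4-hydroxy-2,2-dimethyl-3a,4,5,7a-tetrahydro-1,3-benzodioxol-7a-yl]methyl benzoate | O=C(OC[C@@]12C=CC[C@@H](O)[C@@H]1OC(C)(C)O2)c1ccccc1 | intermediate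
13 | [(3aS,4R,7aS)-4-{[tert-butyl(dimethyl)silyl]oxy}-2,2-dimethyl-3a,4,5,7a-tetrahydro-1,3-benzodioxol-7a-yl]methyl benzoate | O=C(OC[C@@]12C=CC[C@@H](O[Si](C)(C)C(C)(C)C)[C@@H]1OC(C)(C)O2)c1ccccc1 | intermediate
14 | [(3aS,4R,7S,7aS)-4-{[tert-butyl(dimethyl)silyl]oxy}-7-hydroperoxy-2,2-dimethyl-3a,4,7,7a-tetrahydro-1,3-benzodioxol-7a-yl]methyl benzoate (not isolated) | O=C(OC[C@@]12[C@@H](OO)C=C[C@@H](O[Si](C)(C)C(C)(C)C)[C@@H]1OC(C)(C)O2)c1ccccc1 | intermediate
15 | [(3aS,4R,7S,7aR)-4-{[tert-butyl(dimethyl)silyl]oxy}-7-hydroxy-2,2-dimethyl-3a,4,7,7a-tetrahydro-1,3-benzodioxol-7a-yl]methyl benzoate | O=C(OC[C@@]12[C@@H](O)C=C[C@@H](O[Si](C)(C)C(C)(C)C)[C@@H]1OC(C)(C)O2)c1ccccc1 | intermediate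
16 | [(3aS,4R,7S,7aR)-7-(benzoyloxy)-4-{[tert-butyl(dimethyl)silyl]oxy}-2,2-dimethyl-3a,4,7,7a-tetrahydro-1,3-benzodioxol-7a-yl]methyl benzoate | O=C(OC[C@@]12[C@@H](OC(=O)c3ccccc3)C=C[C@@H](O[Si](C)(C)C(C)(C)C)[C@@H]1OC(C)(C)O2)c1ccccc1 | intermediate
17 | [(1S,2S,5R,6S)-2-(benzoyloxy)-1,5,6-trihydroxycyclohex-3-en-1-yl]methyl benzoate | O=C(OC[C@@]1(O)[C@@H](OC(=O)c2ccccc2)C=C[C@@H](O)[C@@H]1O)c1ccccc1 | target

## Step count and least certain steps

Total step count: 12. Longest linear sequence: 12 steps (1 to 17); 7 and 9 enter as reagents.

**Step 6 (key step).** The most likely failure is weak discrimination between the two enantiotopic alkenes, because two cis-alkenes in a flat ring give the ligand little to grip. The Lewis-acidic metal may also promote loss of water from the bis-allylic carbinol with aromatisation, and a second oxygen transfer may consume product.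
Fallback, by known chemistry: from 8, hydroxyl-directed epoxidation without asymmetric induction (VO(acac)2, tert-butyl hydroperoxide, CH2Cl2, 0 °C) should give the racemic syn epoxy alcohol F1. It is taken through the conditions of steps 7 and 8 to the racemic triol F2 and the racemic acetonide F3, which has a single secondary hydroxyl. F3 is resolved by lipase-catalysed acylation (immobilised Candida antarctica lipase B, vinyl chloroacetate, tert-butyl methyl ether). By the empirical size rule for secondary alcohols the enantiomer with (R) configuration at C5 should be acylated faster, giving the chloroacetate F4. F4 is separated from the unreacted half of F3 and cleaved with thiourea and NaHCO3 in ethanol, returning to the route at 12. Should the enzyme prefer the other enantiomer, the unreacted alcohol is 12 itself.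

**Step 10.** The alkene is 1,2-disubstituted and flanked by an electron-poor allylic carbon, so slow ene reaction with bleaching of the sensitiser is the main risk. Partial attack from the hydroxyl face and radical allylic shift of the hydroperoxide are lesser ones.
Fallback: from 13, epoxidation with 3-chloroperoxybenzoic acid (NaHCO3, CH2Cl2) from the arm face should give the C2/C3 epoxide F5. Phenylselenide (PhSeSePh, NaBH4, EtOH) opens it at C3, away from the quaternary C1, to the hydroxy selenide F6. Oxidation with H2O2 and syn elimination of the selenoxide toward C4 then gives 15.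

**Step 7.** Water may attack C6 in part, or the carbonyl oxygen of the C7 benzoate, which sits on the arm face behind C6, may take part. That would invert C6 or move the ester.
Fallback: from 10, opening under chelation control with Ti(OiPr)4 and chloroacetic acid, in which the metal binds the C1 oxygen and the oxirane and directs the carboxylate to C5, should give the 5-O-chloroacetyl diol F7. Cleavage with thiourea and NaHCO3 returns to the route at 11.

**Step 3.** The dienolate may react in part at its γ-carbon or add to the sulfonimine by-product, and the product may lose water to an arene on work-up.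
Fallback: from 3, trapping of the lithium enolate (LiN(iPr)2, Me3SiCl, THF, −78 °C) gives the silyl ketene acetal F8. Rubottom oxidation with 3-chloroperoxybenzoic acid (NaHCO3, hexane–CH2Cl2, −20 °C) gives the 1-silyloxy ester F9, which is desilylated with K2CO3 in methanol to return at 5. No imine and no free alkoxide are present in this variant.

## Further compounds

F1 | step 6 | racemic [(1S*,2S*,6S*)-2-hydroxy-7-oxabicyclo[4.1.0]hept-3-en-2-yl]methyl benzoate (rac-10; one enantiomer drawn) | O=C(OC[C@@]1(O)C=CC[C@H]2[C@@H]1O2)c1ccccc1
F2 | step 6 | racemic [(1S*,5R*,6S*)-1,5,6-trihydroxycyclohex-2-en-1-yl]methyl benzoate (rac-11; one enantiomer drawn) | O=C(OC[C@@]1(O)C=CC[C@@H](O)[C@@H]1O)c1ccccc1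
F3 | step 6 | racemic [(3aS*,4R*,7aS*)-4-hydroxy-2,2-dimethyl-3a,4,5,7a-tetrahydro-1,3-benzodioxol-7a-yl]methyl benzoate (rac-12; one enantiomer drawn) | O=C(OC[C@@]12C=CC[C@@H](O)[C@@H]1OC(C)(C)O2)c1ccccc1
F4 | step 6 | [(3aS,4R,7aS)-4-[(chloroacetyl)oxy]-2,2-dimethyl-3a,4,5,7a-tetrahydro-1,3-benzodioxol-7a-yl]methyl benzoate | O=C(OC[C@@]12C=CC[C@@H](OC(=O)CCl)[C@@H]1OC(C)(C)O2)c1ccccc1
F5 | step 10 | C2/C3 epoxide of 13 with the oxirane on the arm face | O=C(OC[C@@]12[C@H]3O[C@H]3C[C@@H](O[Si](C)(C)C(C)(C)C)[C@@H]1OC(C)(C)O2)c1ccccc1
F6 | step 10 | hydroxy selenide: C2–OH on the arm face, C3–SePh on the hydroxyl face, otherwise as 13 | O=C(OC[C@@]12[C@@H](O)[C@H]([Se]c3ccccc3)C[C@@H](O[Si](C)(C)C(C)(C)C)[C@@H]1OC(C)(C)O2)c1ccccc1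
F7 | step 7 | [(1S,5R,6S)-5-[(chloroacetyl)oxy]-1,6-dihydroxycyclohex-2-en-1-yl]methyl benzoate | O=C(OC[C@@]1(O)C=CC[C@@H](OC(=O)CCl)[C@@H]1O)c1ccccc1
F8 | step 3 | [(cyclohexa-2,5-dien-1-ylidene)(methoxy)methoxy]trimethylsilane | COC(O[Si](C)(C)C)=C1C=CCC=C1
F9 | step 3 | methyl 1-[(trimethylsilyl)oxy]cyclohexa-2,5-diene-1-carboxylate | COC(=O)C1(O[Si](C)(C)C)C=CCC=C1
A1 | alternative 1 | cyclohexene-fused isoxazoline with a tert-butyldimethylsilyloxy group on quaternary C1 and the C5/C6 acetonide | CC(C)(C)[Si](C)(C)O[C@]12CON=C1C=C[C@H]1OC(C)(C)O[C@@H]12
A2 | alternative 1 | (2S,3S)-tartaric acid | OC(=O)[C@@H](O)[C@H](O)C(O)=O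
A3 | alternative 2 | dihydroxyacetone phosphate | O=C(CO)COP(=O)(O)O
A4 | alternative 2 | 4-nitrobutanal | O=CCCC[N+](=O)[O-]
A5 | alternative 2 | nitrocyclitol phosphate (C1, C5 and C6 as in 17; nitro group on C2; C3 and C4 methylenes) | O=P(O)(O)OC[C@@]1(O)[C@H]([N+](=O)[O-])CC[C@@H](O)[C@@H]1O
A6 | alternative 3 | cyclohexenecarboxylic acid with C7 as the acid, the C1/C6 acetonide, the C2 4-methoxybenzyl ether and the C5 tert-butyldimethylsilyl ether | OC(=O)[C@@]1(OC2(C)C)[C@@H](OCc3ccc(OC)cc3)C=C[C@@H](O[Si](C)(C)C(C)(C)C)[C@@H]1O2
A7 | alternative 3 | D-mannose (open-chain form) | OC[C@@H](O)[C@@H](O)[C@H](O)[C@H](O)C=O
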